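**Retrosynthetic overview**
1. The target is read as a germacranolide: a ten-membered carbocycle C1–C10 (C1 ketone, C4=C5 E-olefin, C14 on C10, C15 on C4) fused at C6/C7 to a butenolide (C6–O–C12(=O)–C11=C7, C13 = CH2OAc on C11). The last operations are C13 desilylation and acetylation of O13 and the tertiary O10.
2. Key disconnection C3–C4: the γ,δ-unsaturated ketone O=C1–C2–C3–C4(C15)=C5 inside the ten-membered ring, with C5 bound to the lactone carbinol C6, is the retron of a ruthenium-catalysed redox coupling of a C1 vinyl carbinol with a C4≡C5 propynyl group on C6. One operation closes the ring, sets the 4E geometry and creates the C1 ketone.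
3. The seco precursor comes from a butenolide first built the wrong way round (carbonyl at C6; acylketene esterification/Knoevenagel with a dihydroxyacetone ether). It is then turned round: propynyl addition at C6, 1,3-syn reduction, oxidative relactonisation onto C12.
4. Stereochemistry: C10 (with C8, C9, C1, C14) from (R)-citramalic acid; C8 by CBS reduction; C6 relayed from C8.
5. Ring order: provisional butenolide (C6 carbonyl) → final butenolide (C12 carbonyl) → ten-membered ring.

Key step: step 14

Remark: locants follow germacrane numbering as defined in line 1; compound 23 is carried as both C1 epimers, because C1 becomes the ketone in step 14.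

**Step 1**
Reactants: 1 (R)-citramalic acid
Product: 2 (2R)-2-methylbutane-1,2,4-triol
Conditions: BH3·SMe2, B(OMe)3, THF, 0 °C to rt; MeOH
Reagents that add atoms: none
Why: Borane reduces both carboxylic acids and cannot touch the quaternary carbinol, so the chiral-pool centre (future C10) is carried over unchanged (borane reduction of carboxylic acids).

**Step 2**
Reactants: 2 (2R)-2-methylbutane-1,2,4-triol
Product: 3 acetonide alcohol
Conditions: 2,2-dimethoxypropane, p-TsOH (cat.), acetone, rt
Reagents that add atoms: 2,2-dimethoxypropane, COC(C)(C)OC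
Why: Under thermodynamic control the five-membered 1,2-acetonide (O10/O1) should form, because the alternative 1,3-dioxane would carry an axial substituent next to the axial acetal methyl; the C8 primary alcohol stays free (acetal formation).

**Step 3**
Reactants: 3 acetonide alcohol
Product: 4 acetonide acid
Conditions: TEMPO (cat.), NaOCl (cat.), NaClO2, MeCN/phosphate buffer pH 6.7, 35 °C
Reagents that add atoms: sodium chlorite, [Na+].[O-]Cl=O
Why: Nitroxyl/chlorite oxidation takes the primary alcohol to the acid (C8) at a buffered pH that the acetonide tolerates (TEMPO/chlorite oxidation).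

**Step 4**
Reactants: 4 acetonide acid; 5 Meldrum's acid
Product: 6 acyl Meldrum's acid
Conditions: EDC·HCl, DMAP, CH2Cl2, 0 °C to rt
Reagents that add atoms: none
Why: Carbodiimide activation and C-acylation of Meldrum's acid gives a storable acylketene precursor that brings in C7 and C6 (C-acylation of Meldrum's acid).

**Step 5**
Reactants: 7 1,3-dihydroxyacetone
Product: 8 mono-TBDPS ether of dihydroxyacetone
Conditions: TBDPSCl (1 equiv), imidazole, DMF, 0 °C
Reagents that add atoms: tert-butyl(chloro)diphenylsilane, CC(C)(C)[Si](Cl)(c1ccccc1)c1ccccc1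
Why: Mono-silylation with one equivalent of the bulky chlorosilane differentiates the two CH2O arms that become C12 (free OH) and C13 (silyl ether) (silyl ether formation).

**Step 6**
Reactants: 6 acyl Meldrum's acid; 8 mono-TBDPS ether of dihydroxyacetone
Product: 11 3-acyl butenolide (lactone carbonyl at C6), via acylketene 9 (not isolated), via β-keto ester 10 (not isolated)
Conditions: toluene, 90 °C; then Et3N (cat.), 4 Å MS, rt
Reagents that add atoms: none
Why: Thermolysis of 6 gives acylketene 9, which the hydroxy ketone traps as β-keto ester 10; amine-mediated intramolecular Knoevenagel condensation of the C7 methylene onto the C11 ketone (5-exo-trig aldol, then dehydration) closes the butenolide (acylketene esterification, Knoevenagel condensation).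

**Step 7**
Reactants: 11 3-acyl butenolide
Product: 12 (8S)-carbinol butenolide
Conditions: (R)-2-methyl-CBS-oxazaborolidine (0.5 equiv), catecholborane, toluene, −78 °C
Reagents that add atoms: none
Why: With the fully substituted alkenyl carbon C7 as the large and the C9 methylene as the small group, the (R)-oxazaborolidine should deliver hydride to give (8S), while lactone and tetrasubstituted alkene are not reduced at −78 °C (Corey–Bakshi–Shibata reduction).

**Step 8**
Reactants: 12 (8S)-carbinol butenolide; 13 1-propynyllithium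
Product: 15 (6R,8S)-triol, via hydroxy ynone 14 (not isolated)
Conditions: CeCl3, THF, −78 °C; then MeOH, Et2BOMe, NaBH4, −78 °C
Reagents that add atoms: none
Why: The weakly basic propynylcerium reagent should add once to the lactone carbonyl C6 without γ-deprotonation; methanol frees hydroxy ynone 14 from its hemiketal, and reduction through the boron chelate between O8 and the C6 carbonyl (C9 held out of the enone plane by allylic 1,3-strain) delivers hydride anti to C9, setting (6R) 1,3-syn to C8 (organocerium addition to a lactone, Narasaka–Prasad reduction).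

**Step 9**
Reactants: 15 (6R,8S)-triol
Product: 18 transposed butenolide (lactone carbonyl at C12), via hydroxy enal 16 (not isolated), via lactol 17 (not isolated)
Conditions: TEMPO (cat.), PhI(OAc)2, CH2Cl2, rt
Reagents that add atoms: none
Why: The primary allylic alcohol should be oxidised much faster than the two secondary ones to enal 16, which the cis C6 hydroxyl traps as lactol 17; this is oxidised on to the lactone, so the ring oxygen now sits on C6 and the carbonyl on C12, with C6 untouched (TEMPO oxidative lactonisation of a 1,4-diol).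

**Step 10**
Reactants: 18 transposed butenolide
Product: 19 8-methacrylate
Conditions: methacrylic anhydride, Et3N, DMAP (cat.), CH2Cl2, 0 °C
Reagents that add atoms: methacrylic anhydride, CC(=C)C(=O)OC(=O)C(C)=C
Why: The only free hydroxyl (C8) is acylated; the short reaction at 0 °C should avoid γ-epimerisation at C6 (DMAP-catalysed acylation).

**Step 11**
Reactants: 19 8-methacrylate
Product: 20 1,10-diol
Conditions: AcOH/THF/H2O (3:1:1), 40 °C
Reagents that add atoms: none
Why: Aqueous acetic acid hydrolyses the terminal acetonide, while the TBDPS ether, the methacrylate and the lactone are stable (acetal hydrolysis).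

**Step 12**
Reactants: 20 1,10-diol
Product: 21 C1 aldehyde
Conditions: SO3·pyridine, DMSO, iPr2NEt, CH2Cl2, 0 °C
Reagents that add atoms: none
Why: Activated-DMSO oxidation converts the primary alcohol into the aldehyde without glycol cleavage; the aldehyde has no α-hydrogen and the tertiary alcohol cannot be oxidised (Parikh–Doering oxidation).

**Step 13**
Reactants: 21 C1 aldehyde; 22 vinyl bromide
Product: 23 C1 vinyl carbinol
Conditions: CrCl2, NiCl2 (cat.), DMSO/THF, rt
Reagents that add atoms: none
Why: The vinylchromium reagent adds to the aldehyde only and leaves lactone, esters and alkyne untouched; no control at C1 is needed (Nozaki–Hiyama–Kishi reaction).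

**Step 14**
Reactants: 23 C1 vinyl carbinol
Product: 25 macrocyclic 10-hydroxy-1-ketone, via macrocyclic enol 24 (not isolated)
Conditions: CpRu(MeCN)3PF6 (20 mol %), acetone, 0.002 M, slow addition, 50 °C
Reagents that add atoms: none
Why: Proposed new method: the cationic CpRu fragment should bind the monosubstituted alkene C2=C3 and the alkyne C4≡C5 and couple them oxidatively to a ruthenacyclopentene that already contains the new C3–C4 bond (Ru on C5 and C2), after which β-hydride elimination of the carbinol hydrogen at C1 and reductive elimination of C5–H release enol 24, which tautomerises to ketone 25, so that the step is an isomerisation without any stoichiometric reagent. The closest known reaction type is the intermolecular ruthenium-catalysed coupling of allylic alcohols with alkynes to γ,δ-unsaturated ketones, together with the use of the parent alkene–alkyne coupling for large-ring closure; untested is the closure of a ten-membered ring with both alkyne carbons inside the ring. The ten-membered carbocycle closes in the 10-endo mode with respect to both π-systems (C2, C3, C4, C5 all become ring atoms). No stereocentre is created; the new stereo-element is the C4=C5 bond, and its E geometry is fixed by the cis addition of C3 and H across the alkyne within the metallacycle. The step needs regioselectivity at the alkyne (C3 to the methyl-bearing C4, not to C5, which would give a nine-membered ring with an exocyclic ethylidene), secured by the small methyl group against the branched, oxygen-bearing C6 that prefers the ruthenium-bound carbon, and chemoselectivity for the allylic alcohol alkene, secured because the 1,1-disubstituted conjugated methacrylate and the tetrasubstituted butenolide alkene are poor partners for this catalyst. High dilution with slow addition suppresses dimerisation, and the planar butenolide, which holds C6 and C8 on the same sp2 carbon C7, shortens the chain that has to fold.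

**Step 15**
Reactants: 25 macrocyclic 10-hydroxy-1-ketone
Product: 26 10,13-diol
Conditions: HF·pyridine, THF/pyridine, 0 °C to rt
Reagents that add atoms: none
Why: Buffered fluoride cleaves the primary TBDPS ether without affecting the α-hydroxy ketone, the esters or the lactone (fluoride desilylation).

**Step 16**
Reactants: 26 10,13-diol
Product: 27 target
Conditions: Ac2O, Bi(OTf)3 (5 mol %), MeCN, 0 °C
Reagents that add atoms: acetic anhydride, CC(=O)OC(C)=O
Why: Lewis-acid-catalysed acylation is strong enough to esterify the tertiary α-ketol hydroxyl at C10 together with the primary C13 hydroxyl under mild, non-basic conditions (Bi(OTf)3-catalysed acetylation).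

**Compound list**
1 | (R)-citramalic acid [(2R)-2-hydroxy-2-methylbutanedioic acid] | OC(=O)C[C@@](C)(O)C(=O)O | starting material
2 | (2R)-2-methylbutane-1,2,4-triol | OCC[C@@](C)(O)CO | intermediate
3 | 2-[(4R)-2,2,4-trimethyl-1,3-dioxolan-4-yl]ethan-1-ol | OCC[C@@](C)(OC1(C)C)CO1 | intermediate
4 | 2-[(4R)-2,2,4-trimethyl-1,3-dioxolan-4-yl]acetic acid | OC(=O)C[C@@](C)(OC1(C)C)CO1 | intermediate
5 | Meldrum's acid (2,2-dimethyl-1,3-dioxane-4,6-dione) | CC1(C)OC(=O)CC(=O)O1 | starting material
6 | 5-{1-hydroxy-2-[(4R)-2,2,4-trimethyl-1,3-dioxolan-4-yl]ethylidene}-2,2-dimethyl-1,3-dioxane-4,6-dione | CC1(C)OC(=O)C(=C(O)C[C@@](C)(OC2(C)C)CO2)C(=O)O1 | intermediate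
7 | 1,3-dihydroxyacetone (sold as its dimer) | OCC(=O)CO | starting material
8 | 1-[(tert-butyldiphenylsilyl)oxy]-3-hydroxypropan-2-one | OCC(=O)CO[Si](c1ccccc1)(c1ccccc1)C(C)(C)C | intermediate
9 | 4-[(4R)-2,2,4-trimethyl-1,3-dioxolan-4-yl]but-1-ene-1,3-dione (acylketene) | O=C=CC(=O)C[C@@](C)(OC1(C)C)CO1 | intermediate (not isolated)
10 | 3-[(tert-butyldiphenylsilyl)oxy]-2-oxopropyl 3-oxo-4-[(4R)-2,2,4-trimethyl-1,3-dioxolan-4-yl]butanoate | CC(C)(C)[Si](c1ccccc1)(c1ccccc1)OCC(=O)COC(=O)CC(=O)C[C@@](C)(OC2(C)C)CO2 | intermediate (not isolated)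
11 | 4-{[(tert-butyldiphenylsilyl)oxy]methyl}-3-{2-[(4R)-2,2,4-trimethyl-1,3-dioxolan-4-yl]acetyl}furan-2(5H)-one | O=C1OCC(CO[Si](c2ccccc2)(c2ccccc2)C(C)(C)C)=C1C(=O)C[C@@](C)(OC3(C)C)CO3 | intermediate
12 | 4-{[(tert-butyldiphenylsilyl)oxy]methyl}-3-{(1S)-1-hydroxy-2-[(4R)-2,2,4-trimethyl-1,3-dioxolan-4-yl]ethyl}furan-2(5H)-one | O=C1OCC(CO[Si](c2ccccc2)(c2ccccc2)C(C)(C)C)=C1[C@@H](O)C[C@@](C)(OC3(C)C)CO3 | intermediate
13 | 1-propynyllithium | [Li]C#CC | starting material
14 | (2E)-2-{[(tert-butyldiphenylsilyl)oxy]methyl}-1-hydroxy-3-{(1S)-1-hydroxy-2-[(4R)-2,2,4-trimethyl-1,3-dioxolan-4-yl]ethyl}hept-2-en-5-yn-4-one (open form of the cyclic hemiketal; CH2OH cis to the ynone carbonyl) | CC#CC(=O)/C(=C(\CO)CO[Si](c1ccccc1)(c1ccccc1)C(C)(C)C)[C@@H](O)C[C@@](C)(OC2(C)C)CO2 | intermediate (not isolated)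
15 | (2E,4R)-2-{[(tert-butyldiphenylsilyl)oxy]methyl}-3-{(1S)-1-hydroxy-2-[(4R)-2,2,4-trimethyl-1,3-dioxolan-4-yl]ethyl}hept-2-en-5-yne-1,4-diol | CC#C[C@@H](O)/C(=C(\CO)CO[Si](c1ccccc1)(c1ccccc1)C(C)(C)C)[C@@H](O)C[C@@](C)(OC2(C)C)CO2 | intermediate
16 | (2Z,4R)-2-{[(tert-butyldiphenylsilyl)oxy]methyl}-4-hydroxy-3-{(1S)-1-hydroxy-2-[(4R)-2,2,4-trimethyl-1,3-dioxolan-4-yl]ethyl}hept-2-en-5-ynal | CC#C[C@@H](O)/C(=C(\C=O)CO[Si](c1ccccc1)(c1ccccc1)C(C)(C)C)[C@@H](O)C[C@@](C)(OC2(C)C)CO2 | intermediate (not isolated)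
17 | (5R)-3-{[(tert-butyldiphenylsilyl)oxy]methyl}-4-{(1S)-1-hydroxy-2-[(4R)-2,2,4-trimethyl-1,3-dioxolan-4-yl]ethyl}-5-(prop-1-yn-1-yl)-2,5-dihydrofuran-2-ol (both anomers) | CC#C[C@H]1OC(O)C(CO[Si](c2ccccc2)(c2ccccc2)C(C)(C)C)=C1[C@@H](O)C[C@@](C)(OC3(C)C)CO3 | intermediate (not isolated)
18 | (5R)-3-{[(tert-butyldiphenylsilyl)oxy]methyl}-4-{(1S)-1-hydroxy-2-[(4R)-2,2,4-trimethyl-1,3-dioxolan-4-yl]ethyl}-5-(prop-1-yn-1-yl)furan-2(5H)-one | CC#C[C@H]1OC(=O)C(CO[Si](c2ccccc2)(c2ccccc2)C(C)(C)C)=C1[C@@H](O)C[C@@](C)(OC3(C)C)CO3 | intermediate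
19 | (1S)-1-[(2R)-4-{[(tert-butyldiphenylsilyl)oxy]methyl}-5-oxo-2-(prop-1-yn-1-yl)-2,5-dihydrofuran-3-yl]-2-[(4R)-2,2,4-trimethyl-1,3-dioxolan-4-yl]ethyl 2-methylprop-2-enoate | CC#C[C@H]1OC(=O)C(CO[Si](c2ccccc2)(c2ccccc2)C(C)(C)C)=C1[C@@H](OC(=O)C(C)=C)C[C@@](C)(OC3(C)C)CO3 | intermediate
20 | (1S,3R)-1-[(2R)-4-{[(tert-butyldiphenylsilyl)oxy]methyl}-5-oxo-2-(prop-1-yn-1-yl)-2,5-dihydrofuran-3-yl]-3,4-dihydroxy-3-methylbutyl 2-methylprop-2-enoate | CC#C[C@H]1OC(=O)C(CO[Si](c2ccccc2)(c2ccccc2)C(C)(C)C)=C1[C@@H](OC(=O)C(C)=C)C[C@@](C)(O)CO | intermediate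
21 | (1S,3R)-1-[(2R)-4-{[(tert-butyldiphenylsilyl)oxy]methyl}-5-oxo-2-(prop-1-yn-1-yl)-2,5-dihydrofuran-3-yl]-3-hydroxy-3-methyl-4-oxobutyl 2-methylprop-2-enoate | CC#C[C@H]1OC(=O)C(CO[Si](c2ccccc2)(c2ccccc2)C(C)(C)C)=C1[C@@H](OC(=O)C(C)=C)C[C@@](C)(O)C=O | intermediate
22 | vinyl bromide (bromoethene) | C=CBr | starting material
23 | (1S,3R,4RS)-1-[(2R)-4-{[(tert-butyldiphenylsilyl)oxy]methyl}-5-oxo-2-(prop-1-yn-1-yl)-2,5-dihydrofuran-3-yl]-3,4-dihydroxy-3-methylhex-5-en-1-yl 2-methylprop-2-enoate (both epimers at the vinyl carbinol, C1 of the target) | CC#C[C@H]1OC(=O)C(CO[Si](c2ccccc2)(c2ccccc2)C(C)(C)C)=C1[C@@H](OC(=O)C(C)=C)C[C@@](C)(O)C(O)C=C | intermediate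
24 | (4E,6R,8S,10R)-13-[(tert-butyldiphenylsilyl)oxy]-1,10-dihydroxy-8-[(2-methylprop-2-enoyl)oxy]germacra-1,4,7(11)-trien-12,6-olide (C1 enol) | C/C1=C\[C@H]2OC(=O)C(CO[Si](c3ccccc3)(c3ccccc3)C(C)(C)C)=C2[C@@H](OC(=O)C(C)=C)C[C@@](C)(O)C(O)=CC1 | intermediate (not isolated)
25 | (4E,6R,8S,10R)-13-[(tert-butyldiphenylsilyl)oxy]-10-hydroxy-8-[(2-methylprop-2-enoyl)oxy]-1-oxogermacra-4,7(11)-dien-12,6-olide | C/C1=C\[C@H]2OC(=O)C(CO[Si](c3ccccc3)(c3ccccc3)C(C)(C)C)=C2[C@@H](OC(=O)C(C)=C)C[C@@](C)(O)C(=O)CC1 | intermediate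
26 | (4E,6R,8S,10R)-10,13-dihydroxy-8-[(2-methylprop-2-enoyl)oxy]-1-oxogermacra-4,7(11)-dien-12,6-olide | C/C1=C\[C@H]2OC(=O)C(CO)=C2[C@@H](OC(=O)C(C)=C)C[C@@](C)(O)C(=O)CC1 | intermediate
27 | (4E,6R,8S,10R)-10,13-diacetoxy-8-[(2-methylprop-2-enoyl)oxy]-1-oxogermacra-4,7(11)-dien-12,6-olide (CNP0115165.1) | C=C(C)C(=O)O[C@H]1C[C@@](C)(OC(C)=O)C(=O)CC/C(C)=C/[C@H]2OC(=O)C(COC(C)=O)=C12 | target

**Step count**
Total steps: 16. Longest linear sequence: 15 steps (steps 1–4 and 6–16; step 5 is a one-step side branch).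

**Steps most likely to fail**

Step 14 (Proposed new method). The ring closure may lose to intermolecular coupling, to plain redox isomerisation of the allylic alcohol into the ethyl ketone without C–C bond formation, or to bond formation at C5 instead of C4. The fallback closes the same C3–C4 bond by a B-alkyl Suzuki–Miyaura macrocyclisation, which is known chemistry for medium rings with an E-trisubstituted olefin. It sets out from 23. Palladium-catalysed syn-hydrostannation of the alkyne (n-Bu3SnH, PdCl2(PPh3)2, THF, 0 °C; tin at the less hindered C4) should give the (E)-vinylstannane F1. Iododestannylation (I2, CH2Cl2, 0 °C) should give the (E)-vinyl iodide F2 with retention. Hydroboration of the terminal alkene with excess 9-BBN-H (THF, rt; the hydroxyls are borylated reversibly and freed again by the aqueous base) gives the B-alkyl borane F3. This is cyclised without isolation (Pd(dppf)Cl2, AsPh3, Cs2CO3, DMF/THF/H2O, 0.002 M, rt) to the macrocyclic 1,10-diol F4. Oxidation of the secondary C1 alcohol (Dess–Martin periodinane, NaHCO3, CH2Cl2) brings the route back to 25.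

Step 8. The sequence may fail by acid-induced dehydration of the hemiketal to a furan, by enolisation at C12 instead of carbonyl addition, or by poor facial selectivity in the ynone reduction. The fallback replaces the one-flask sequence by an open-chain, reagent-controlled one. It sets out from 12. Aminolysis of the lactone (MeNHOMe·HCl, AlMe3, CH2Cl2, 0 °C) gives the hydroxy Weinreb amide F5. Both hydroxyls are silylated at once (TESOTf, 2,6-lutidine, −78 °C) to the bis-TES ether F6. 1-Propynylmagnesium bromide (THF, 0 °C) gives the silyl-protected ynone F7, which cannot cyclise. CBS reduction with the (S)-oxazaborolidine and catecholborane (alkynyl as the small group) should give the (6R)-propargylic alcohol F8. Removal of both TES groups (HF·pyridine, THF, 0 °C; the TBDPS ether stays) returns the route to 15.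

Step 7. The reduction may fail by poor facial discrimination between the two flanks of the ketone or by competing 1,4-reduction of the doubly activated alkene. The fallback replaces reagent control by substrate control from the chiral-pool centre. It sets out from 11. Acetonide hydrolysis (AcOH/THF/H2O, 40 °C) gives the keto diol F9. Narasaka–Prasad reduction (Et2BOMe, NaBH4, THF/MeOH, −78 °C), directed by the tertiary C10 hydroxyl with the larger C1 arm equatorial in the boron chelate, should give the 1,3-syn (8S)-triol F10. Re-formation of the terminal acetonide (2,2-dimethoxypropane, PPTS, acetone), favoured over the strained 1,3-dioxane, returns the route to 12.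

**Further compounds**
F1 | step 14 | (E)-vinylstannane: 23 with H on C5 and n-Bu3Sn on C4 (tin trans to C6) | C/C([Sn](CCCC)(CCCC)CCCC)=C\[C@H]1OC(=O)C(CO[Si](c2ccccc2)(c2ccccc2)C(C)(C)C)=C1[C@@H](OC(=O)C(C)=C)C[C@@](C)(O)C(O)C=C
F2 | step 14 | (E)-vinyl iodide: iodine on C4, trans to C6 | C/C(I)=C\[C@H]1OC(=O)C(CO[Si](c2ccccc2)(c2ccccc2)C(C)(C)C)=C1[C@@H](OC(=O)C(C)=C)C[C@@](C)(O)C(O)C=C
F3 | step 14 | B-alkyl borane: F2 with 9-borabicyclo[3.3.1]nonan-9-yl on C3 | C/C(I)=C\[C@H]1OC(=O)C(CO[Si](c2ccccc2)(c2ccccc2)C(C)(C)C)=C1[C@@H](OC(=O)C(C)=C)C[C@@](C)(O)C(O)CCB1C2CCCC1CCC2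
F4 | step 14 | (4E,6R,8S,10R)-13-[(tert-butyldiphenylsilyl)oxy]-1,10-dihydroxy-8-[(2-methylprop-2-enoyl)oxy]germacra-4,7(11)-dien-12,6-olide (both C1 epimers) | C/C1=C\[C@H]2OC(=O)C(CO[Si](c3ccccc3)(c3ccccc3)C(C)(C)C)=C2[C@@H](OC(=O)C(C)=C)C[C@@](C)(O)C(O)CC1
F5 | step 8 | hydroxy Weinreb amide from ring-opening of 12 (amide carbonyl C6 cis to the C12 CH2OH) | CON(C)C(=O)/C(=C(\CO)CO[Si](c1ccccc1)(c1ccccc1)C(C)(C)C)[C@@H](O)C[C@@](C)(OC2(C)C)CO2
F6 | step 8 | bis-TES ether of F5 (O8 and O12 silylated) | CON(C)C(=O)/C(=C(\CO[Si](CC)(CC)CC)CO[Si](c1ccccc1)(c1ccccc1)C(C)(C)C)[C@@H](O[Si](CC)(CC)CC)C[C@@](C)(OC2(C)C)CO2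
F7 | step 8 | silyl-protected ynone (propynyl ketone at C6) | CC#CC(=O)/C(=C(\CO[Si](CC)(CC)CC)CO[Si](c1ccccc1)(c1ccccc1)C(C)(C)C)[C@@H](O[Si](CC)(CC)CC)C[C@@](C)(OC2(C)C)CO2
F8 | step 8 | (6R)-propargylic alcohol, bis-TES ether of 15 | CC#C[C@@H](O)/C(=C(\CO[Si](CC)(CC)CC)CO[Si](c1ccccc1)(c1ccccc1)C(C)(C)C)[C@@H](O[Si](CC)(CC)CC)C[C@@](C)(OC2(C)C)CO2
F9 | step 7 | 4-{[(tert-butyldiphenylsilyl)oxy]methyl}-3-[(3R)-3,4-dihydroxy-3-methylbutanoyl]furan-2(5H)-one | O=C1OCC(CO[Si](c2ccccc2)(c2ccccc2)C(C)(C)C)=C1C(=O)C[C@@](C)(O)CO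
F10 | step 7 | 4-{[(tert-butyldiphenylsilyl)oxy]methyl}-3-[(1S,3R)-1,3,4-trihydroxy-3-methylbutyl]furan-2(5H)-one | O=C1OCC(CO[Si](c2ccccc2)(c2ccccc2)C(C)(C)C)=C1[C@@H](O)C[C@@](C)(O)CO
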